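**Retrosynthetic overview** (ring atoms numbered as in benzofuran-2(3H)-one: O1, C2(=O), C3, C3a, C4–C7, C7a)

1. The target is the hydroxy-quinone-methide tautomer of the o-quinone of a 5,6-dihydroxy-3-arylbenzofuran-2(3H)-one. The six-membered ring can therefore be built as an arene with methyl-protected oxygens, then unmasked (BBr3) and oxidised (Ag2O) at the very end.
2. Key disconnection: C7a–C7 and C4–C5 of the carbocycle, a one-pot [3+3] union of butenolide 6 with the C3 dielectrophile 10 (β-OTf carbon = C7, enol-ether carbon = C6, ester carbon = C5).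
3. Enabling feature: the two carbons flanking the ring fusion, the O-bearing C7a and the aryl-bearing C4 on C3a, are the γ- and γ′-positions of the butenolide C2(=O)–C3=C3a, so both are vinylogously acidic. The remaining C5(OH)–C6(=O)–C7(Ph) triad is an oxidised phenylpyruvate unit.
4. Ring order: the three aryl rings are bought; the butenolide ring comes from an ester alkylation/intramolecular aldol condensation of two (4-methoxyphenyl)acetic units (step 2); the six-membered carbocycle is closed last (step 5).

Key step: step 5

Remark on the chemistry: the target has no stereocentre and no stereogenic double bond, so it is one achiral compound. The sp3 centres of intermediates (C2 of 9, C7a of 11, C3 of 12 and 13) are racemic and disappear before the end.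

**Step 1**
Reactants: 1 (4-methoxyphenyl)acetyl chloride
Product: 3 1-bromo-3-(4-methoxyphenyl)propan-2-one, via diazoketone 2 (not isolated)
Conditions: CH2N2 (2.5 equiv), Et2O, 0 °C to rt; then 48% aq. HBr, 0 °C
Reagents that add atoms: diazomethane C=[N+]=[N-]; hydrogen bromide Br
Why: C-acylation of diazomethane (first stage of an Arndt–Eistert sequence, excess reagent trapping HCl) should give the α-diazoketone, which HBr protonates at carbon so that bromide displaces N2 to give the bromomethyl ketone.

**Step 2**
Reactants: 3 1-bromo-3-(4-methoxyphenyl)propan-2-one; 4 (4-methoxyphenyl)acetic acid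
Product: 6 4-(4-methoxybenzyl)-3-(4-methoxyphenyl)furan-2(5H)-one, via keto ester 5 (not isolated)
Conditions: Et3N (1.1 equiv), MeCN, rt; then DBU (1.5 equiv), 0 °C to rt
Reagents that add atoms: none
Why: SN2 alkylation of the carboxylate by the α-bromoketone, then an intramolecular aldol (Knoevenagel-type) condensation of the arylacetate CH2 onto the ketone with dehydration, the standard route to 3-aryl-4-substituted 2(5H)-furanones, should give the conjugated butenolide.

**Step 3**
Reactants: 7 methyl methoxyacetate; 8 benzoyl chloride
Product: 9 methyl 2-methoxy-3-oxo-3-phenylpropanoate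
Conditions: LDA (2.1 equiv), THF, −78 °C; then PhCOCl, −78 to 0 °C; aq. NH4Cl
Reagents that add atoms: none
Why: Crossed Claisen C-acylation of the lithium ester enolate by the non-enolisable acid chloride, with the second equivalent of base holding the more acidic β-keto ester as its enolate so that it is not acylated again.

**Step 4**
Reactants: 9 methyl 2-methoxy-3-oxo-3-phenylpropanoate
Product: 10 methyl (E)-2-methoxy-3-phenyl-3-(triflyloxy)prop-2-enoate
Conditions: NaH (1.1 equiv), CH2Cl2, 0 °C; then Tf2O, −78 to 0 °C
Reagents that add atoms: trifluoromethanesulfonic anhydride O=S(=O)(OS(=O)(=O)C(F)(F)F)C(F)(F)F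
Why: O-sulfonylation of the chelated sodium enolate of the β-keto ester should give the enol triflate with OTf cis to the ester, a base-stable, non-enolisable acrylate carrying a β-leaving group; the geometry is not critical because it can equilibrate after step 5 has formed the first bond.

**Step 5**
Reactants: 6 4-(4-methoxybenzyl)-3-(4-methoxyphenyl)furan-2(5H)-one; 10 methyl (E)-2-methoxy-3-phenyl-3-(triflyloxy)prop-2-enoate
Product: 12 5-hydroxy-6-methoxy-3,4-bis(4-methoxyphenyl)-7-phenyl-1-benzofuran-2(3H)-one, via addition–elimination adduct 11 (not isolated)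
Conditions: KHMDS (2.1 equiv), THF, −78 °C; 10, −78 to 0 °C; then KHMDS (1.2 equiv), 0 to 50 °C; degassed aq. HCl, Ar
Reagents that add atoms: none
Why: Proposed new method: a one-pot anionic [3+3] benzannulation in which the potassium 2-furanolate of 6 (aromatic, formed by loss of the ring γ-H at C7a) should add through C7a to the β-carbon of acrylate 10 and expel triflate (addition–elimination, C7a–C7 bond), after which the excess base lets the γ′-benzylic carbon C4 attack the ester carbonyl (Dieckmann acylation, C4–C5 bond, loss of methoxide) and two prototropic shifts aromatise the new ring to the phenoxide/lactone enolate of 12. The closest known reaction types are the [3+3] cyclocondensations of 1,3-C,C-dinucleophiles (β-keto ester dianions, 1,3-bis-silyl enol ethers) with β-alkoxy- or β-halo-acrylates to give phenols, the γ-selective vinylogous Michael additions of butenolide-derived furanolates, and Dieckmann/aromatisation closures of the Hauser and Staunton–Weinreb kind; new is their union on a 4-benzylbutenolide. The six-membered carbocycle is the only ring closed, in the 6-(enolexo)-exo-trig Dieckmann mode, and closure from C3 instead of C4 is excluded because it would give a bridged, anti-Bredt bicycle. No stereocentre needs control: the C7a centre of 11 is lost on aromatisation and C3 of 12 is a labile racemic centre that becomes sp2 in step 6. The step needs γ (C7a) attack rather than γ′ (C4) or α (C3) attack in the first bond, which the aromaticity of the 2-oxidofuran and the fully substituted, hindered C3 should secure, and it needs the ester cis to C7a, which the geometry of 10 and C7–C6 rotation in the delocalised anion of 11 should secure. Aromatisation makes the sequence irreversible.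

**Step 6**
Reactants: 12 5-hydroxy-6-methoxy-3,4-bis(4-methoxyphenyl)-7-phenyl-1-benzofuran-2(3H)-one
Product: 14 peniophorin, via leucopeniophorin 13 (not isolated)
Conditions: BBr3 (6 equiv), CH2Cl2, −78 °C to rt; H2O, EtOAc, Ar; then Ag2O (1.1 equiv), acetone, rt, dark; dilute HCl wash
Reagents that add atoms: none
Why: BBr3 should cleave the three aryl methyl ethers while the aryl lactone survives at or below room temperature, and Ag2O should oxidise the freed catechol to the 5,6-o-quinone, which tautomerises (C3–H to O5) to the more conjugated 5-hydroxy quinone methide, the target.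

**Compound list**
1 | (4-methoxyphenyl)acetyl chloride | COc1ccc(CC(=O)Cl)cc1 | starting material
2 | 1-diazo-3-(4-methoxyphenyl)propan-2-one | COc1ccc(CC(=O)C=[N+]=[N-])cc1 | intermediate
3 | 1-bromo-3-(4-methoxyphenyl)propan-2-one | COc1ccc(CC(=O)CBr)cc1 | intermediate
4 | (4-methoxyphenyl)acetic acid | COc1ccc(CC(=O)O)cc1 | starting material
5 | 3-(4-methoxyphenyl)-2-oxopropyl (4-methoxyphenyl)acetate | COc1ccc(CC(=O)OCC(=O)Cc2ccc(OC)cc2)cc1 | intermediate
6 | 4-(4-methoxybenzyl)-3-(4-methoxyphenyl)furan-2(5H)-one | COc1ccc(CC2=C(c3ccc(OC)cc3)C(=O)OC2)cc1 | intermediate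
7 | methyl methoxyacetate | COCC(=O)OC | starting material
8 | benzoyl chloride | O=C(Cl)c1ccccc1 | starting material
9 | methyl 2-methoxy-3-oxo-3-phenylpropanoate (racemic, enolisable) | COC(C(=O)OC)C(=O)c1ccccc1 | intermediate
10 | methyl (E)-2-methoxy-3-phenyl-3-(triflyloxy)prop-2-enoate (OTf cis to CO2Me) | COC(=O)/C(OC)=C(\OS(=O)(=O)C(F)(F)F)c1ccccc1 | intermediate
11 | methyl (E)-2-methoxy-3-[3-(4-methoxybenzyl)-4-(4-methoxyphenyl)-5-oxo-2,5-dihydrofuran-2-yl]-3-phenylprop-2-enoate (racemic) | COC(=O)/C(OC)=C(\C1OC(=O)C(c2ccc(OC)cc2)=C1Cc1ccc(OC)cc1)c1ccccc1 | intermediate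
12 | 5-hydroxy-6-methoxy-3,4-bis(4-methoxyphenyl)-7-phenyl-1-benzofuran-2(3H)-one (racemic at C3) | O=C1Oc2c(-c3ccccc3)c(OC)c(O)c(-c3ccc(OC)cc3)c2C1c1ccc(OC)cc1 | intermediate
13 | leucopeniophorin, 5,6-dihydroxy-3,4-bis(4-hydroxyphenyl)-7-phenyl-1-benzofuran-2(3H)-one (racemic at C3) | O=C1Oc2c(-c3ccccc3)c(O)c(O)c(-c3ccc(O)cc3)c2C1c1ccc(O)cc1 | intermediate
14 | peniophorin, 5-hydroxy-3,4-bis(4-hydroxyphenyl)-7-phenyl-1-benzofuran-2,6-dione (achiral) | O=C1OC2=C(c3ccccc3)C(=O)C(O)=C(c3ccc(O)cc3)C2=C1c1ccc(O)cc1 | target

**Step count and risks**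
Total steps: 6. Longest linear sequence: 4 (steps 1, 2, 5, 6; the branch 3, 4, 5, 6 is equally long).

Steps most likely to fail:

1. Step 5 (proposed new method). The first C–C bond may form at the benzylic γ′-carbon instead of the ring γ-carbon, which would lead to the regioisomeric arene. The addition–elimination at the fully substituted β-carbon of 10 may be slow and lose out to proton transfer. The Dieckmann closure may stall on the strongly stabilised anion of 11. The fallback uses known reaction types only and reverses the polarity of the first bond, so that C7a is the electrophile and the ring closure is an isolated Dieckmann condensation. It sets out from 6, which TBSOTf/Et3N (CH2Cl2, 0 °C) should convert into the aromatic tert-butyl{[4-(4-methoxybenzyl)-3-(4-methoxyphenyl)furan-2-yl]oxy}dimethylsilane F1. Oxidation of this silyloxyfuran with mCPBA (CH2Cl2, −20 °C) should give the γ-hydroxybutenolide 5-hydroxy-4-(4-methoxybenzyl)-3-(4-methoxyphenyl)furan-2(5H)-one F2, with the position fixed by the furan ring. BF3·OEt2 (CH2Cl2, 0 °C) should ionise this pseudo-acid to the acyloxocarbenium ion, which the enol of methyl phenylpyruvate (assumed commercial) should capture at its benzylic carbon to give methyl 3-[3-(4-methoxybenzyl)-4-(4-methoxyphenyl)-5-oxo-2,5-dihydrofuran-2-yl]-2-oxo-3-phenylpropanoate F3. KOt-Bu (THF, 0 °C to rt, Ar) should then close the ring by Dieckmann acylation of the benzylic carbon on the ester and aromatise it to 5,6-dihydroxy-3,4-bis(4-methoxyphenyl)-7-phenyl-1-benzofuran-2(3H)-one F4. BBr3 should cleave its two aryl methyl ethers to give 13, where the fallback rejoins the route at the Ag2O stage of step 6.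

2. Step 2. Enolisation on the benzyl side of the ketone may lead to O-to-C acyl transfer or to migration of the double bond out of conjugation, instead of the aldol condensation. The fallback builds the butenolide first and attaches the benzyl group by cross-coupling. It sets out from 4, which MeOH/H2SO4 should esterify to methyl (4-methoxyphenyl)acetate F5. Methyl glycolate and KOt-Bu (DMF, rt) should convert this by tandem transesterification/Dieckmann condensation into 4-hydroxy-3-(4-methoxyphenyl)furan-2(5H)-one F6. Tf2O/Et3N (CH2Cl2, −78 °C) should give 4-(4-methoxyphenyl)-5-oxo-2,5-dihydrofuran-3-yl trifluoromethanesulfonate F7. Negishi coupling with (4-methoxybenzyl)zinc chloride (Pd(PPh3)4, THF, rt) should give 6, where the route continues.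

3. Step 6. Cleavage of the hindered ring methyl ether at C6 may be incomplete, BBr3 may open the lactone on prolonged exposure, and the polyphenol may over-oxidise at the Ag2O stage. The fallback sets the oxidation level first by oxidative demethylation and then cleaves only the two unhindered ethers. It sets out from 12, which PhI(OAc)2 (MeCN/H2O, 0 °C) should oxidise at the 2-methoxyphenol unit to the o-quinone with loss of methanol; this tautomerises to peniophorin 4′,4″-di-O-methyl ether, 5-hydroxy-3,4-bis(4-methoxyphenyl)-7-phenyl-1-benzofuran-2,6-dione F8. BBr3 (CH2Cl2, −78 to 0 °C) should then give 14.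

**Further compounds**
F1 | step 5 | tert-butyl{[4-(4-methoxybenzyl)-3-(4-methoxyphenyl)furan-2-yl]oxy}dimethylsilane | COc1ccc(Cc2coc(O[Si](C)(C)C(C)(C)C)c2-c2ccc(OC)cc2)cc1
F2 | step 5 | 5-hydroxy-4-(4-methoxybenzyl)-3-(4-methoxyphenyl)furan-2(5H)-one (racemic) | COc1ccc(CC2=C(c3ccc(OC)cc3)C(=O)OC2O)cc1
F3 | step 5 | methyl 3-[3-(4-methoxybenzyl)-4-(4-methoxyphenyl)-5-oxo-2,5-dihydrofuran-2-yl]-2-oxo-3-phenylpropanoate (diastereomer mixture, racemic) | COC(=O)C(=O)C(c1ccccc1)C1OC(=O)C(c2ccc(OC)cc2)=C1Cc1ccc(OC)cc1
F4 | step 5 | 5,6-dihydroxy-3,4-bis(4-methoxyphenyl)-7-phenyl-1-benzofuran-2(3H)-one (racemic at C3) | O=C1Oc2c(-c3ccccc3)c(O)c(O)c(-c3ccc(OC)cc3)c2C1c1ccc(OC)cc1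
F5 | step 2 | methyl (4-methoxyphenyl)acetate | COC(=O)Cc1ccc(OC)cc1
F6 | step 2 | 4-hydroxy-3-(4-methoxyphenyl)furan-2(5H)-one | O=C1OCC(O)=C1c1ccc(OC)cc1
F7 | step 2 | 4-(4-methoxyphenyl)-5-oxo-2,5-dihydrofuran-3-yl trifluoromethanesulfonate | O=C1OCC(OS(=O)(=O)C(F)(F)F)=C1c1ccc(OC)cc1
F8 | step 6 | 5-hydroxy-3,4-bis(4-methoxyphenyl)-7-phenyl-1-benzofuran-2,6-dione | O=C1OC2=C(c3ccccc3)C(=O)C(O)=C(c3ccc(OC)cc3)C2=C1c1ccc(OC)cc1
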